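If reagent stands in large excess over substrate, I take its concentration as constant and the rate as pseudo-first-order in substrate, so that equal products of reagent charge and time give equal conversion. I test that rule of thumb on these flasks.

| flask | left-handed substrate | right-handed substrate | reagent | remark | time |
|---|---|---|---|---|---|
| birch | 1.1 M | 1.1 M | 2.5 M | run made earlier |  |
| theta | 1.1 M | 1.1 M | 2.75 M |  | 1.5 h |
| eta | 1.1 M | 1.1 M | 2.00 M |  | 5.0 h |

- birch (time / min: left-handed product / %, left-handed substrate / %): 5.00: 4, 48; 15.0: 10, 38; 25.0: 16, 36; 40.0: 22, 34; 50.0: 26, 28; 80.0: 31, 26; 90.0: 31, 26

(each reading ± 1.5 percentage points)

- reagent is single-handed; left-handed substrate and right-handed substrate are mirror images of each other, charged as a racemate, each of them at the stated concentration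
- steps that have been proposed: reagent + left-handed substrate -> left-handed product; reagent + right-handed substrate -> right-handed product; left-handed substrate <-> right-handed substrate; reagent <-> dormant form
- the handed part of reagent does not stay in what it makes, so the products of the two hands are mirror images too

* which one finishes higher in amount of left-handed product, in percent of the left-handed substrate and right-handed substrate together charged ("neither" within 2 percentage points) (theta / eta / neither)
* amount of left-handed product at the end, in percent of the left-handed substrate and right-handed substrate together charged, theta
* amount of left-handed product at the end, in percent of the left-handed substrate and right-handed substrate together charged, eta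

Birch ends with 31% left-handed product at 90.0 min. Scaled in proportion to reagent charge times time, a crude use of the rule, this gives theta 34.1% and eta 82.7%.

The rule treats the concentration of reagent as constant, so its border is the ratio E of reagent charged over both substrates charged, which for eta is 0.909. Each product takes one reagent, so an E below one is also a ceiling on total product, for eta 90.9% of the substrates charged. The rule needs E far above one, but theta has 1.25 and in eta reagent is the limiting reagent. If right-handed substrate stands near left-handed substrate at the end of birch, the left-handed product is, as a reading, 64.6% of all product. At that share my estimate of eta's ceiling for left-handed product is 58.7%, and the rule's figure for eta is higher than that, so it stops working there. Theta stands at 1.10 times the reagent charge times time of birch, a short step from a reading, so I commit to 34.1% for theta. I commit to eta higher than theta and below that estimated ceiling, since the charge times time of eta is greater.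

The forecast gives 34% for theta and 39% for eta, so eta higher, and it warns of its weak step: “If reagent effectively dies, eta stalls near 29%, so this is uncertain.”

Theta gives 33.4% and eta 41.2%, so eta finishes higher.

    reagent + left-handed substrate → left-handed product (k = 0.00710 /M/min)
    reagent + right-handed substrate → right-handed product (k = 0.00420 /M/min)
    left-handed substrate ⇌ right-handed substrate (k = 0.0260 /min)
    reagent ⇌ dormant form (K = 0.510, k = 0.00800 /min)

At 5.00 h eta holds 66.7% as product of both hands, less than its ceiling of 90.9%. At 50.0 h eta holds 89.9%, with 0.739% of its reagent free and 0.00795 M of dormant form.

With 0.80 M of reagent, otherwise as eta, E scales to 0.364, a ceiling of 36.4% product and, at the share read from birch, an estimated 23.5% left-handed product. That neighbour flask gives 19.2% left-handed and 11.5% right-handed product at 5.00 h, together 30.8%.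

The numbers in the tables are simulated from invented constants; scatter was added.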